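## Structural features

The target is a monocyclic 1,2-dioxane (O1–O2–C3–C4–C5–C6). C3 carries a methyl acetate arm (C1–C2), C4 a methyl group, and the quaternary C6 a methyl group and the chain C7–C12, CH2–C(CH3)=CH–CH=CH–CH2–Ph, with (8E,10E) geometry. The stereocentres are C3 (S), C4 (R) and C6 (R). C3 and C4 are adjacent and trans; in the chair with the C4 methyl equatorial, the acetate arm is equatorial, the C6 methyl axial and the long chain equatorial. The fragile elements are the O–O bond (reductants, low-valent metals, phosphines, strong nucleophiles), the β-peroxy ester (deprotonation at C2 expels the peroxide by E1cB), and the skipped diene with its doubly activated C12 methylene, which would not survive ozone or strong acid. The real difficulty is placing O–O between a secondary carbon and a fully substituted one, with C3 and C6 controlled relative to C4; plain C–O displacement is unattractive at C6. The key step uses the fact that C3 and C6 are 1,4-related through C4–C5 and both bonded to the O1–O2 unit: removing the two oxygens and joining C3 to C6 by a double bond gives a cyclobutene (C3=C6–C5–C4). Ozonolysis of that ring alkene in methanol puts O–O back between exactly those two carbons. C4 is the only stereocentre carried through and afterwards anchors the ring conformation for setting C6 and C3.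

## Logic of the disconnections

30 is cut at the C9–C10 bond between two alkene carbons, giving 27 and 29. This keeps the ozone- and acid-sensitive diene out of every peroxide-forming step and removes nine carbons at once. The forward coupling must tolerate the O–O bond and the base-labile β-peroxy ester, so it needs a weak base and mild temperature, with retention of both alkene geometries.

29 is cut at its C–B bond back to 28. The forward step is a syn, anti-Markovnikov hydroboration that must not isomerise the propargylic benzylic position.

27 is cut at the C3–H bond back to 25, in which C3 is a methyl peroxyketal. C3 comes out of the ring-forming step as a ketal carbon, so hydrogen has to be added as hydride to a C3 cation. The forward step must deliver hydride axially and keep the ring intact.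

25 is cut at the C6–CH3 bond back to 23. C6 was an alkene carbon of the four-membered ring and can carry only one carbon substituent there, so the methyl group must be added to the ketal afterwards. The forward step must pick C6 over C3 and attack axially.

23 is cut at C3–O1 and C6–O2, with O1–O2 coming from ozone, which restores the C3=C6 bond of 15. The heterocycle, the peroxide and both ketal carbons disappear and one stereocentre is left in a small carbocycle. The forward step must cleave the ring alkene and not the bromoalkene, and methanol must trap the carbonyl oxide.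

15 is cut at the bond between the ring alkene carbon and the allylic CH2, giving 10 and 14. The cut is convergent and sits away from the stereocentre. The forward coupling must react at the allylic C–Br bond and leave the vinylic one, without moving either alkene.

14 is taken back through 13 to 11: the allylic C–Br bond by functional group change, then the C–CH3 and vinylic C–Br bonds across the alkyne. Syn carbometalation fixes the E geometry in one operation.

10 is cut at C–B back to 9, and 9 at C–OTf and the side-chain C–H back to 7. Generating the enolate by hydride addition to the exocyclic enone fixes its position on the substituted ring carbon. Deprotonating a 2-substituted cyclobutanone would favour the other side kinetically and risk self-condensation under equilibrating conditions, which is why the two-carbon arm is brought in as a glyoxylate and not as a haloacetate. The forward step needs 1,4- and not 1,2-addition.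

7 is cut at the exocyclic C=C back to 5, and 5 at the C–C bond between the ring α-carbon and the carbinol carbon back to 3 and 4. The ester arm arrives at the right oxidation level from a commercial C2 unit. Bond formation is regiospecific and involves no free enolate, so the enantiomeric purity of 3 is kept.

3 is cut at the O–Si bond and the α C–H bond back to 1. The forward step must distinguish the two enantiotopic methylene groups of 1; this is the only reagent-controlled stereochemical event of the route and it sets C4 of the target.

## Other disconnections considered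

Alternative 1: The cut is the C6–O2 bond. In the forward step the hydroperoxy oxetane A1 would be treated with TMSOTf; its C3 hydroperoxide would attack the quaternary oxetane carbon from the side opposite the ring oxygen, giving dioxane A2 with inversion at C6 and a free C8 hydroxyl.
- In its favour: C6 is set stereospecifically from a centre built by ordinary chemistry, Lewis-acid opening of oxetanes by hydroperoxides is a known reaction type, and no ozone is needed.
- Against it: A1 needs a configurationally pure secondary hydroperoxide at C3, which is hard to install and to carry. The tertiary oxetane carbon may ionise and lose the inversion. A2 has neither the C8 methyl group nor the C8=C9 alkene, and C1 is still a silyl ether; oxidising C8 would put a carbonyl β to the C6 peroxide oxygen and invite E1cB ring opening before methyl addition and a regio- and E-selective dehydration.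
- Structure: both plans set C6 after C4. Alternative 1 does so with precedent and stereospecificity, which is better than the untested methyl transfer of step 10.
- Mechanism: one SN2-type ring closure against a three-event cascade; comparable in risk.
- Step economy: the chosen plan is clearly shorter after ring formation (three steps from 23 to 30, against at least seven from A2).

Alternative 2: The cut is the O1–O2 bond. In the forward step the bis(aminooxy) ester A3 would be oxidised with PhI(OAc)2; the two nitrogens would couple and leave as N2, and the two oxygen termini would have to combine to give dioxane A4.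
- In its favour: the peroxide is made last, so no earlier step has to tolerate it; this is a real advantage over the chosen plan, which carries O–O through three further steps. C3 and C6 are fixed beforehand as C–O bonds and are not touched. A4 already has the C8 methyl group and the C8=C9 alkene, which equals the chosen plan.
- Against it: loss of N2 leaves two oxygen-centred radicals. The tertiary one at C6 can fragment by β-scission to an allyl-type radical, and the pair can fragment to two carbonyl groups and an alkene, both in competition with O–O recombination; intermolecular N–N coupling would demand high dilution. A tertiary aminooxy group of defined configuration at C6 is hard to make. A4 still needs desilylation, oxidation and a base-mediated olefination next to a base-labile β-peroxy ester.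
- Structure: equal on the side chain and better on stereochemical security at C3.
- Mechanism: radical recombination as a ring-forming peroxide synthesis is far less precedented than Criegee chemistry.
- Step economy: similar after the key step, longer before it.

Alternative 3: The cuts are C3–O1 and C1–C2. In the forward step the unsaturated tertiary hydroperoxide A5 would be treated with PdCl2(MeCN)2 (divalent palladium), CO, methanol and a reoxidant; 6-exo peroxypalladation of the terminal alkene, CO insertion and methanolysis would give dioxane ester A6.
- In its favour: the ring, the C3 stereocentre, the C1–C2 bond and the ester at its final oxidation level are formed in one step, more per step than in the chosen plan and with no ketal adjustments afterwards. Cyclisation of unsaturated hydroperoxides on divalent palladium is a known reaction type.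
- Against it: hydroperoxides oxidise and ligate palladium, so ketone formation at the alkene, β-hydride elimination before CO insertion and decomposition of the hydroperoxide all compete. The C10=C11 alkene can also bind the metal. A5 needs a tertiary hydroperoxide of defined configuration at C6, and A6 again lacks the C8 methyl group and the C8=C9 alkene, with the same β-peroxy carbonyl problem as in alternative 1.
- Structure: better at C1–C3, worse at C6 and C8.
- Mechanism: the carbonylative termination with a peroxide nucleophile is an extension of known chemistry, about as uncertain as step 10 of the chosen plan.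
- Step economy: the best single step of the three, but the end game is longer than from 23.

Key step: step 9

Assumption: the (S,S)-amide is taken to give the (3R)-enol ether 3, by analogy with the sense known for 4-substituted cyclohexanones; if the four-membered ring responds in the opposite sense, the (R,R)-amide is used and nothing else changes. Compound 4 is used as the monomer freshly liberated from its commercial hemiacetal or polymer.

## Route

Step 1
Reactants: 1 3-methylcyclobutan-1-one
Product: 3 trimethyl{[(3R)-3-methylcyclobut-1-en-1-yl]oxy}silane, via lithium enolate 2 (not isolated)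
Conditions: (S,S)-bis(1-phenylethyl)amine, n-BuLi, THF, −78 °C; TMSCl (5 equiv) then 1, −100 °C
Reagents that add atoms: chlorotrimethylsilane, C[Si](C)(C)Cl
Why: Enantioselective deprotonation by a C2-symmetric chiral lithium amide with internal silyl quench; the base chooses between the two enantiotopic α-methylene groups, and that choice fixes the methyl-bearing carbon (the future C4) as R. The reaction type is established for 3-substituted cyclobutanones.

Step 2
Reactants: 3 trimethyl{[(3R)-3-methylcyclobut-1-en-1-yl]oxy}silane; 4 methyl glyoxylate
Product: 5 methyl 2-hydroxy-2-[(2R)-2-methyl-4-oxocyclobutyl]acetate (diastereomers at ring C1 and at the carbinol carbon)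
Conditions: TiCl4, CH2Cl2, −78 °C; aq. NaHCO3
Reagents that add atoms: none
Why: Mukaiyama aldol addition; only the enol carbon attacks the activated aldehyde, so the C–C bond forms next to the methyl-bearing carbon, and with no free enolate present no proton transfer can erode the enantiomeric purity. The two new stereocentres are removed in steps 3 and 4.

Step 3
Reactants: 5 methyl 2-hydroxy-2-[(2R)-2-methyl-4-oxocyclobutyl]acetate
Product: 7 methyl (2E)-2-[(2R)-2-methyl-4-oxocyclobutylidene]acetate, via mesylate 6 (not isolated)
Conditions: MsCl, Et3N, CH2Cl2, −20 → 0 °C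
Reagents that add atoms: none
Why: Mesylation and E1cB elimination through the ketone enol give the exocyclic enone ester (either alkene geometry serves); triethylamine at 0 °C is too weak to deprotonate the γ-position, so the methyl stereocentre is untouched.

Step 4
Reactants: 7 methyl (2E)-2-[(2R)-2-methyl-4-oxocyclobutylidene]acetate
Product: 9 methyl 2-[(4R)-4-methyl-2-(trifluoromethylsulfonyloxy)cyclobut-1-en-1-yl]acetate, via lithium enolate 8 (not isolated)
Conditions: LiBH(s-Bu)3, THF, −78 °C; then N-(5-chloropyridin-2-yl)bis(trifluoromethanesulfonyl)imide, −78 → 0 °C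
Reagents that add atoms: N-(5-chloropyridin-2-yl)bis(trifluoromethanesulfonyl)imide, O=S(=O)(N(c1ccc(Cl)cn1)S(=O)(=O)C(F)(F)F)C(F)(F)F
Why: Conjugate reduction of an s-cis enone by a hindered borohydride followed by O-triflation of the enolate; hydride adds to the exocyclic carbon (β to the ketone, α to the ester), so the enolate and the enol triflate can only form toward the substituted ring carbon.

Step 5
Reactants: 9 methyl 2-[(4R)-4-methyl-2-(trifluoromethylsulfonyloxy)cyclobut-1-en-1-yl]acetate
Product: 10 methyl 2-[(4R)-4-methyl-2-(4,4,5,5-tetramethyl-1,3,2-dioxaborolan-2-yl)cyclobut-1-en-1-yl]acetate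
Conditions: B2pin2, PdCl2(PPh3)2 (3 mol%), PPh3, PhOK, toluene, 50 °C
Reagents that add atoms: bis(pinacolato)diboron, CC1(C)OB(OC1(C)C)B1OC(C)(C)C(C)(C)O1
Why: Miyaura borylation of an alkenyl triflate; potassium phenoxide is basic enough for transmetalation but not for isomerising the β,γ-unsaturated ester.

Step 6
Reactants: 11 prop-2-yn-1-ol
Product: 13 (E)-3-bromo-2-methylprop-2-en-1-ol, via alkenylalane 12 (not isolated)
Conditions: AlMe3 (3 equiv), Cp2ZrCl2 (0.25 equiv), CH2Cl2, 0 °C → rt; then NBS, THF, −30 → 0 °C; aq. potassium sodium tartrate
Reagents that add atoms: trimethylaluminium, C[Al](C)C; N-bromosuccinimide, O=C1CCC(=O)N1Br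
Why: Zirconium-catalysed carboalumination (Negishi) adds methyl and aluminium syn across the alkyne with aluminium at the terminus; bromodealumination with retention gives the (E)-bromoalkene.

Step 7
Reactants: 13 (E)-3-bromo-2-methylprop-2-en-1-ol
Product: 14 (E)-1,3-dibromo-2-methylprop-1-ene
Conditions: CBr4, PPh3, CH2Cl2, 0 °C
Reagents that add atoms: carbon tetrabromide, BrC(Br)(Br)Br
Why: Appel bromination converts the primary allylic alcohol into the bromide under neutral conditions without touching the vinylic bromide or the alkene geometry.

Step 8
Reactants: 10 methyl 2-[(4R)-4-methyl-2-(4,4,5,5-tetramethyl-1,3,2-dioxaborolan-2-yl)cyclobut-1-en-1-yl]acetate; 14 (E)-1,3-dibromo-2-methylprop-1-ene (1.5 equiv)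
Product: 15 methyl 2-[(4R)-2-[(E)-3-bromo-2-methylprop-2-enyl]-4-methylcyclobut-1-en-1-yl]acetate
Conditions: Pd(PPh3)4 (5 mol%), CsF, THF, 45 °C
Reagents that add atoms: none
Why: Suzuki–Miyaura sp2–sp3 coupling; zerovalent palladium inserts into the allylic C–Br bond far faster than into the vinylic one and the allyl unit couples at its unsubstituted CH2 terminus, so the bromoalkene survives with E geometry. Fluoride activation keeps the medium nearly neutral and the ring alkene in place.

Step 9
Reactants: 15 methyl 2-[(4R)-2-[(E)-3-bromo-2-methylprop-2-enyl]-4-methylcyclobut-1-en-1-yl]acetate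
Product: 23 methyl 2-[(4R)-6-[(E)-3-bromo-2-methylprop-2-enyl]-3,6-dimethoxy-4-methyl-1,2-dioxan-3-yl]acetate (ketal epimers), via primary ozonide 16 (not isolated), via C3 carbonyl oxide 17 (not isolated), via C6 carbonyl oxide 18 (not isolated), via C3 methoxy hydroperoxide 19 (not isolated), via C6 methoxy hydroperoxide 20 (not isolated), via 6-hydroxy-3-methoxy hemiketal 21 (not isolated), via 3-hydroxy-6-methoxy hemiketal 22 (not isolated)
Conditions: O3/O2, CH2Cl2–MeOH (1:1), Sudan Red 7B (trace), −78 °C; N2 purge; then HC(OMe)3, camphorsulfonic acid (10 mol%), −20 °C → rt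
Reagents that add atoms: ozone, [O-][O+]=O; methanol, CO; trimethyl orthoformate, COC(OC)OC
Why: Ozone adds by 1,3-dipolar cycloaddition to the strained, tetrasubstituted ring alkene to give primary ozonide 16, which cycloreverts in either sense to a ketone tethered to a carbonyl oxide (17 or 18). Methanol, present in large excess, adds to the carbonyl oxide faster than the tethered ketone (a poor dipolarophile) can, giving the α-methoxy hydroperoxides 19 and 20. In each, the OOH group adds to the ketone four carbons away by 6-exo-trig hemiketalisation, which forms the second C–O bond and closes the 1,2-dioxane as hemiketals 21 and 22. Acid and orthoformate then cap the hemiketal hydroxyl, so both fragmentation senses converge on one bis(methyl peroxyketal) 23 and no free OH meets AlMe3 in step 10. The closest known reaction type is Criegee ozonolysis in an alcohol followed by cyclisation of the hydroperoxy carbonyl compound to a cyclic peroxide. No lasting stereocentre is created: C3 and C6 are ketal carbons formed as epimers and are reset in steps 10 and 11, and C4 is not involved. The selectivity needed is cleavage of the ring alkene and not the bromoalkene; ring strain and full alkyl substitution on one side and the deactivating halogen on the other secure it, and ozone is titrated at −78 °C to the indicator end point.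

Step 10
Reactants: 23 methyl 2-[(4R)-6-[(E)-3-bromo-2-methylprop-2-enyl]-3,6-dimethoxy-4-methyl-1,2-dioxan-3-yl]acetate
Product: 25 methyl 2-[(4R,6R)-6-[(E)-3-bromo-2-methylprop-2-enyl]-3-methoxy-4,6-dimethyl-1,2-dioxan-3-yl]acetate (C3 epimers), via C6 peroxycarbenium triflate 24 (not isolated)
Conditions: AlMe3 (3 equiv), TMSOTf (1.2 equiv), CH2Cl2, −78 °C
Reagents that add atoms: trimethylaluminium, C[Al](C)C
Why: Proposed new method: TMSOTf should ionise the C6 methyl peroxyketal, which is more electron-rich and less hindered than the C3 ketal next to the ester-bearing carbon, to peroxycarbenium ion 24; AlMe3 should then transfer methyl along the axial trajectory of the half-chair with the C4 methyl pseudo-equatorial, giving the axial C6 methyl, that is (6R). The closest known reaction types are AlMe3/TMSOTf methylation of cyclic ketals through oxocarbenium ions and Lewis-acid allylation of 3-alkoxy-1,2-dioxanes through peroxycarbenium ions.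

Step 11
Reactants: 25 methyl 2-[(4R,6R)-6-[(E)-3-bromo-2-methylprop-2-enyl]-3-methoxy-4,6-dimethyl-1,2-dioxan-3-yl]acetate
Product: 27 methyl 2-[(3S,4R,6R)-6-[(E)-3-bromo-2-methylprop-2-enyl]-4,6-dimethyl-1,2-dioxan-3-yl]acetate, via C3 peroxycarbenium triflate 26 (not isolated)
Conditions: Et3SiH (5 equiv), TMSOTf (1.5 equiv), CH2Cl2, −78 → −30 °C
Reagents that add atoms: none
Why: Ionic hydrogenation of a peroxyketal through peroxycarbenium ion 26, the hydride counterpart of the Lewis-acid substitutions of 3-alkoxy-1,2-dioxanes and of the silane reduction of β-keto-ester-derived pyranyl ketals. The quaternary C6 locks the ring (the other half-chair would put the C4 methyl and the C6 chain syn-diaxial), so axial hydride delivery leaves the acetate arm equatorial and trans to the C4 methyl, that is (3S).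

Step 12
Reactants: 28 prop-2-ynylbenzene
Product: 29 4,4,5,5-tetramethyl-2-[(E)-3-phenylprop-1-enyl]-1,3,2-dioxaborolane
Conditions: pinacolborane, Cp2Zr(H)Cl (5 mol%), Et3N (10 mol%), neat, 60 °C
Reagents that add atoms: pinacolborane, CC1(C)OBOC1(C)C
Why: Zirconocene-hydride-catalysed syn hydroboration of the terminal alkyne places boron at the terminus and gives the (E)-alkenylboronate under neutral conditions that do not isomerise the propargylic benzylic position.

Step 13
Reactants: 27 methyl 2-[(3S,4R,6R)-6-[(E)-3-bromo-2-methylprop-2-enyl]-4,6-dimethyl-1,2-dioxan-3-yl]acetate; 29 4,4,5,5-tetramethyl-2-[(E)-3-phenylprop-1-enyl]-1,3,2-dioxaborolane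
Product: 30 methyl 2-[(3S,4R,6R)-4,6-dimethyl-6-[(2E,4E)-2-methyl-6-phenylhexa-2,4-dienyl]-1,2-dioxan-3-yl]acetate
Conditions: Pd(dppf)Cl2 (5 mol%), K3PO4 (2 M aq), THF, 40 °C, degassed
Reagents that add atoms: none
Why: Suzuki–Miyaura coupling of an alkenyl bromide with an alkenylboronate goes with retention at both partners and so gives the (8E,10E)-diene. Palladium cross-coupling in the presence of a 1,2-dioxane is known practice, and the phosphate base at 40 °C is too weak to trigger E1cB opening of the β-peroxy ester.

## Compound list

1 | 3-methylcyclobutan-1-one | CC1CC(=O)C1 | starting material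
2 | lithium (3R)-3-methylcyclobut-1-en-1-olate | [Li+].[O-]C1=C[C@H](C)C1 | intermediate (not isolated)
3 | trimethyl{[(3R)-3-methylcyclobut-1-en-1-yl]oxy}silane | C[Si](C)(C)OC1=C[C@H](C)C1 | intermediate
4 | methyl glyoxylate (methyl 2-oxoacetate) | COC(=O)C=O | starting material
5 | methyl 2-hydroxy-2-[(2R)-2-methyl-4-oxocyclobutyl]acetate (diastereomers at ring C1 and the carbinol carbon) | COC(=O)C(O)C1C(=O)C[C@H]1C | intermediate
6 | methyl 2-(methylsulfonyloxy)-2-[(2R)-2-methyl-4-oxocyclobutyl]acetate | COC(=O)C(OS(C)(=O)=O)C1C(=O)C[C@H]1C | intermediate (not isolated)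
7 | methyl (2E)-2-[(2R)-2-methyl-4-oxocyclobutylidene]acetate | COC(=O)/C=C1/C(=O)C[C@H]1C | intermediate
8 | lithium (3R)-2-(2-methoxy-2-oxoethyl)-3-methylcyclobut-1-en-1-olate | COC(=O)CC1=C([O-])C[C@H]1C.[Li+] | intermediate (not isolated)
9 | methyl 2-[(4R)-4-methyl-2-(trifluoromethylsulfonyloxy)cyclobut-1-en-1-yl]acetate | COC(=O)CC1=C(OS(=O)(=O)C(F)(F)F)C[C@H]1C | intermediate
10 | methyl 2-[(4R)-4-methyl-2-(4,4,5,5-tetramethyl-1,3,2-dioxaborolan-2-yl)cyclobut-1-en-1-yl]acetate | COC(=O)CC1=C(B2OC(C)(C)C(C)(C)O2)C[C@H]1C | intermediate
11 | prop-2-yn-1-ol | C#CCO | starting material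
12 | dimethylaluminium (E)-3-(dimethylalumanyl)-2-methylprop-2-en-1-olate | C[Al](C)OC/C(C)=C/[Al](C)C | intermediate (not isolated)
13 | (E)-3-bromo-2-methylprop-2-en-1-ol | OC/C(C)=C/Br | intermediate
14 | (E)-1,3-dibromo-2-methylprop-1-ene | BrC/C(C)=C/Br | intermediate
15 | methyl 2-[(4R)-2-[(E)-3-bromo-2-methylprop-2-enyl]-4-methylcyclobut-1-en-1-yl]acetate | COC(=O)CC1=C(C/C(C)=C/Br)C[C@H]1C | intermediate
16 | primary ozonide: methyl 2-[(7R)-5-[(E)-3-bromo-2-methylprop-2-enyl]-7-methyl-2,3,4-trioxabicyclo[3.2.0]heptan-1-yl]acetate | COC(=O)CC12OOOC1(C/C(C)=C/Br)C[C@H]2C | intermediate (not isolated)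
17 | C3 carbonyl oxide of methyl (4R,8E)-9-bromo-4,8-dimethyl-3,6-dioxonon-8-enoate | COC(=O)CC(=[O+][O-])[C@H](C)CC(=O)C/C(C)=C/Br | intermediate (not isolated)
18 | C6 carbonyl oxide of methyl (4R,8E)-9-bromo-4,8-dimethyl-3,6-dioxonon-8-enoate | COC(=O)CC(=O)[C@H](C)CC(=[O+][O-])C/C(C)=C/Br | intermediate (not isolated)
19 | methyl (4R,8E)-9-bromo-3-hydroperoxy-3-methoxy-4,8-dimethyl-6-oxonon-8-enoate | COC(=O)CC(OC)(OO)[C@H](C)CC(=O)C/C(C)=C/Br | intermediate (not isolated)
20 | methyl (4R,8E)-9-bromo-6-hydroperoxy-6-methoxy-4,8-dimethyl-3-oxonon-8-enoate | COC(=O)CC(=O)[C@H](C)CC(OC)(OO)C/C(C)=C/Br | intermediate (not isolated)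
21 | methyl 2-[(4R)-6-[(E)-3-bromo-2-methylprop-2-enyl]-6-hydroxy-3-methoxy-4-methyl-1,2-dioxan-3-yl]acetate (ketal epimers) | COC(=O)CC1(OC)OOC(O)(C/C(C)=C/Br)C[C@H]1C | intermediate (not isolated)
22 | methyl 2-[(4R)-6-[(E)-3-bromo-2-methylprop-2-enyl]-3-hydroxy-6-methoxy-4-methyl-1,2-dioxan-3-yl]acetate (ketal epimers) | COC(=O)CC1(O)OOC(OC)(C/C(C)=C/Br)C[C@H]1C | intermediate (not isolated)
23 | methyl 2-[(4R)-6-[(E)-3-bromo-2-methylprop-2-enyl]-3,6-dimethoxy-4-methyl-1,2-dioxan-3-yl]acetate (ketal epimers) | COC(=O)CC1(OC)OOC(OC)(C/C(C)=C/Br)C[C@H]1C | intermediate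
24 | C6 peroxycarbenium triflate derived from 23 | COC(=O)CC1(OC)O[O+]=C(C/C(C)=C/Br)C[C@H]1C.[O-]S(=O)(=O)C(F)(F)F | intermediate (not isolated)
25 | methyl 2-[(4R,6R)-6-[(E)-3-bromo-2-methylprop-2-enyl]-3-methoxy-4,6-dimethyl-1,2-dioxan-3-yl]acetate (C3 epimers) | COC(=O)CC1(OC)OO[C@@](C)(C/C(C)=C/Br)C[C@H]1C | intermediate
26 | C3 peroxycarbenium triflate derived from 25 | COC(=O)CC1=[O+]O[C@@](C)(C/C(C)=C/Br)C[C@H]1C.[O-]S(=O)(=O)C(F)(F)F | intermediate (not isolated)
27 | methyl 2-[(3S,4R,6R)-6-[(E)-3-bromo-2-methylprop-2-enyl]-4,6-dimethyl-1,2-dioxan-3-yl]acetate | COC(=O)C[C@@H]1OO[C@@](C)(C/C(C)=C/Br)C[C@H]1C | intermediate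
28 | prop-2-ynylbenzene | C#CCc1ccccc1 | starting material
29 | 4,4,5,5-tetramethyl-2-[(E)-3-phenylprop-1-enyl]-1,3,2-dioxaborolane | CC1(C)OB(/C=C/Cc2ccccc2)OC1(C)C | intermediate
30 | methyl 2-[(3S,4R,6R)-4,6-dimethyl-6-[(2E,4E)-2-methyl-6-phenylhexa-2,4-dienyl]-1,2-dioxan-3-yl]acetate | COC(=O)C[C@@H]1OO[C@@](C)(C/C(C)=C/C=C/Cc2ccccc2)C[C@H]1C | target

## Step count and least certain steps

Total step count: 13. Longest linear sequence: 10 steps (1, 2, 3, 4, 5, 8, 9, 10, 11, 13).

**Step 10 (methyl transfer to C6).** The most likely failures are loss of site selectivity between the two ketal carbons, attack of the aluminium reagent on the O–O bond before methyl transfer, and proton loss from the cation to enol ethers. The cause is that a peroxycarbenium ion is less stabilised than an ordinary oxocarbenium ion and its pairing with AlMe3 is untested. The fallback uses known chemistry, sets out from 15 and comes back at 27. Reductive ozonolysis of 15 (O3, CH2Cl2, −78 °C; Me2S) gives methyl (4R,8E)-9-bromo-4,8-dimethyl-3,6-dioxonon-8-enoate F1. Excess Ph3P=CH2 (the first equivalent masks the β-keto ester as its enolate) methylenates the C6 ketone to methyl (4R,8E)-9-bromo-4,8-dimethyl-6-methylidene-3-oxonon-8-enoate F2. Mukaiyama–Isayama peroxidation (Co(thd)2, the divalent cobalt bis(2,2,6,6-tetramethylheptane-3,5-dionate), with O2 and Et3SiH) adds H and OOSiEt3 across the 1,1-disubstituted alkene in the Markovnikov sense, which creates the C6 methyl group and the tertiary C6–O bond in methyl (4R,8E)-9-bromo-4,6,8-trimethyl-3-oxo-6-(triethylsilylperoxy)non-8-enoate F3. HCl in methanol removes silicon and the hydroperoxide closes onto the C3 ketone to give methyl 2-[(4R)-6-[(E)-3-bromo-2-methylprop-2-enyl]-3-hydroxy-4,6-dimethyl-1,2-dioxan-3-yl]acetate F4. Et3SiH/TMSOTf as in step 11 then gives 27. The price is that C6 is formed without control, so methyl 2-[(4R,6S)-6-[(E)-3-bromo-2-methylprop-2-enyl]-4,6-dimethyl-1,2-dioxan-3-yl]acetate F5 has to be removed by chromatography.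

**Step 9 (key step).** The most likely failures are capture of the carbonyl oxide by the tethered ketone in competition with methanol (ozonide formation), over-oxidation at the bromoalkene if ozone is overdosed, and acid-promoted loss of hydrogen peroxide with aromatisation to a furan during ketalisation. The cause is that the two carbonyl-derived termini are held close together on a four-carbon tether. The fallback sets out from 15 and comes back at 23: reductive ozonolysis gives the diketone F1 as above; acid-catalysed addition of hydrogen peroxide (urea–hydrogen peroxide, catalytic acid), the standard conversion of 1,4-diketones into 3,6-dihydroxy-1,2-dioxanes, gives methyl 2-[(4R)-6-[(E)-3-bromo-2-methylprop-2-enyl]-3,6-dihydroxy-4-methyl-1,2-dioxan-3-yl]acetate F6; HC(OMe)3, methanol and camphorsulfonic acid convert it into 23.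

**Step 11 (hydride delivery to C3).** The most likely failures are hydride transfer losing to proton loss from the cation or to cleavage of the ring C3–O1 bond, and incomplete axial selectivity. The cause is that the ester-bearing neighbour slows ionisation at C3. The fallback forms the C3–O bond by conjugate addition instead; it sets out from 15 and comes back at 27. F1 and F2 are made as above. NaBH4 reduces the β-keto ester of F2 to methyl (4R,8E)-9-bromo-3-hydroxy-4,8-dimethyl-6-methylidenenon-8-enoate F7. MsCl/Et3N then DBU gives methyl (2E,4R,8E)-9-bromo-4,8-dimethyl-6-methylidenenona-2,8-dienoate F8. Mukaiyama–Isayama peroxidation of the 1,1-disubstituted alkene gives methyl (2E,4R,8E)-9-bromo-4,6,8-trimethyl-6-(triethylsilylperoxy)nona-2,8-dienoate F9. HCl in methanol gives methyl (2E,4R,8E)-9-bromo-6-hydroperoxy-4,6,8-trimethylnona-2,8-dienoate F10. Et2NH in CF3CH2OH then effects the reversible 6-exo-trig oxa-Michael addition, which under thermodynamic control places the acetate arm equatorial and trans to the C4 methyl. 27 is obtained after separation from the (6S) series F5.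

**Step 1 (enantioselective deprotonation).** The most likely failures are insufficient discrimination between the enantiotopic methylene groups and partial equilibration of the enolate before silylation. The cause is that a methyl group is a small steering element. The fallback sets out from 1 and comes back at 5: a proline-derived sulfonamide catalyses the desymmetrising enamine aldol addition of 1 to 4 and gives 5 directly. The catalyst enantiomer is chosen to give the (2R) methyl centre. This fallback adds no compound beyond the list (entry F0).

**Step 4 (conjugate reduction and triflation).** The most likely failure is 1,2-addition of hydride to the strained, very electrophilic ring carbonyl in place of conjugate addition. The fallback sets out from 7 and comes back at 9: RhCl(PPh3)3-catalysed 1,4-hydrosilylation with Et3SiH gives methyl 2-[(4R)-4-methyl-2-(triethylsilyloxy)cyclobut-1-en-1-yl]acetate F11 with the same regiochemistry, and CsF with PhNTf2 in DME converts it into 9.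

## Further compounds

F1 | step 10 | methyl (4R,8E)-9-bromo-4,8-dimethyl-3,6-dioxonon-8-enoate | COC(=O)CC(=O)[C@H](C)CC(=O)C/C(C)=C/Br
F2 | step 10 | methyl (4R,8E)-9-bromo-4,8-dimethyl-6-methylidene-3-oxonon-8-enoate | COC(=O)CC(=O)[C@H](C)CC(=C)C/C(C)=C/Br
F3 | step 10 | methyl (4R,8E)-9-bromo-4,6,8-trimethyl-3-oxo-6-(triethylsilylperoxy)non-8-enoate (C6 epimers) | COC(=O)CC(=O)[C@H](C)CC(C)(OO[Si](CC)(CC)CC)C/C(C)=C/Br
F4 | step 10 | methyl 2-[(4R)-6-[(E)-3-bromo-2-methylprop-2-enyl]-3-hydroxy-4,6-dimethyl-1,2-dioxan-3-yl]acetate (C3 and C6 epimers) | COC(=O)CC1(O)OOC(C)(C/C(C)=C/Br)C[C@H]1C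
F5 | step 10 | methyl 2-[(4R,6S)-6-[(E)-3-bromo-2-methylprop-2-enyl]-4,6-dimethyl-1,2-dioxan-3-yl]acetate (C3 open) | COC(=O)CC1OO[C@](C)(C/C(C)=C/Br)C[C@H]1C
F6 | step 9 | methyl 2-[(4R)-6-[(E)-3-bromo-2-methylprop-2-enyl]-3,6-dihydroxy-4-methyl-1,2-dioxan-3-yl]acetate | COC(=O)CC1(O)OOC(O)(C/C(C)=C/Br)C[C@H]1C
F7 | step 11 | methyl (4R,8E)-9-bromo-3-hydroxy-4,8-dimethyl-6-methylidenenon-8-enoate (C3 epimers) | COC(=O)CC(O)[C@H](C)CC(=C)C/C(C)=C/Br
F8 | step 11 | methyl (2E,4R,8E)-9-bromo-4,8-dimethyl-6-methylidenenona-2,8-dienoate | COC(=O)/C=C/[C@H](C)CC(=C)C/C(C)=C/Br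
F9 | step 11 | methyl (2E,4R,8E)-9-bromo-4,6,8-trimethyl-6-(triethylsilylperoxy)nona-2,8-dienoate (C6 epimers) | COC(=O)/C=C/[C@H](C)CC(C)(OO[Si](CC)(CC)CC)C/C(C)=C/Br
F10 | step 11 | methyl (2E,4R,8E)-9-bromo-6-hydroperoxy-4,6,8-trimethylnona-2,8-dienoate (C6 epimers) | COC(=O)/C=C/[C@H](C)CC(C)(OO)C/C(C)=C/Br
F0 | step 1 | none | none
F11 | step 4 | methyl 2-[(4R)-4-methyl-2-(triethylsilyloxy)cyclobut-1-en-1-yl]acetate | COC(=O)CC1=C(O[Si](CC)(CC)CC)C[C@H]1C
A1 | alternative 1 | tert-butyl-[(3S,4R)-3-hydroperoxy-4-methyl-5-[(2S)-2-methyl-4-[(E)-4-phenylbut-2-enyl]oxetan-2-yl]pentoxy]diphenylsilane | CC(C)(C)[Si](c1ccccc1)(c1ccccc1)OCC[C@H](OO)[C@H](C)C[C@@]2(C)CC(C/C=C/Cc3ccccc3)O2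
A2 | alternative 1 | tert-butyl-[2-[(3S,4R,6R)-6-[(E)-2-hydroxy-6-phenylhex-4-enyl]-4,6-dimethyl-1,2-dioxan-3-yl]ethoxy]diphenylsilane | CC(C)(C)[Si](c1ccccc1)(c1ccccc1)OCC[C@@H]2OO[C@@](C)(CC(O)C/C=C/Cc3ccccc3)C[C@H]2C
A3 | alternative 2 | methyl (3S,4R,6R,8E)-3,6-bis(aminooxy)-10-[tert-butyl(dimethyl)silyl]oxy-4,6,8-trimethyldec-8-enoate | COC(=O)C[C@H](ON)[C@H](C)C[C@@](C)(ON)C/C(C)=C/CO[Si](C)(C)C(C)(C)C
A4 | alternative 2 | methyl 2-[(3S,4R,6R)-6-[(E)-4-[tert-butyl(dimethyl)silyl]oxy-2-methylbut-2-enyl]-4,6-dimethyl-1,2-dioxan-3-yl]acetate | COC(=O)C[C@@H]1OO[C@@](C)(C/C(C)=C/CO[Si](C)(C)C(C)(C)C)C[C@H]1C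
A5 | alternative 3 | tert-butyl-[(3R,5R,9E)-5-hydroperoxy-3,5-dimethyl-11-phenylundeca-1,9-dien-7-yl]oxy-dimethylsilane | C=C[C@H](C)C[C@@](C)(OO)CC(O[Si](C)(C)C(C)(C)C)C/C=C/Cc1ccccc1
A6 | alternative 3 | methyl 2-[(3S,4R,6R)-6-[(E)-2-[tert-butyl(dimethyl)silyl]oxy-6-phenylhex-4-enyl]-4,6-dimethyl-1,2-dioxan-3-yl]acetate | COC(=O)C[C@@H]1OO[C@@](C)(CC(O[Si](C)(C)C(C)(C)C)C/C=C/Cc2ccccc2)C[C@H]1C
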